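**Plan**

Numbering: C1 carries ring C, C2 and C3 the methyls, C4 is CH, ring A is C4a, C5 (OMe), C6 (OH), C7 (OMe), C8 (H), C8a; ring B is C1–C4, C4a, C8a.
Retrosynthesis: the two C–OH bonds (C6, C4') are cut first, since each hydroxyl lies between two methoxy groups where an aryl C–H can be lithiated. Ring A is then cut at C8–C8a, C5–C6, C7–C8 and C4a–C5, and last the C1–C1' biaryl bond and the aryl–acetyl bond.
Enabling feature: at the key stage ring A needs oxygen only at C5 and C7, meta to each other, with CH at C6 and C8. This is the pattern a ketene/oxyalkyne benzannulation delivers, and C1 already bears ring C, so ring A can close only at C4a.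
Forward: ring B is bought as 2,3-dimethylphenol and acetylated ortho; ring C is attached by cross-coupling; the methyl ketone becomes the diazo ketone; ring A is annulated; both ring A oxygens are methylated; the two hydroxyls come last in one operation.
Stereochemistry: none to set; the target has no stereocentre and ring C is symmetric about the C1–C1' axis.

Key step: step 6

Assumption: (triisopropylsilyloxy)acetylene is not treated as a stock item and is made in step 5; 3-phenylisoxazole and (3,5-dimethoxyphenyl)boronic acid are taken as catalogue compounds.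

**Route**

Step 1
Reactants: 1 2,3-dimethylphenol
Product: 3 1-(2-hydroxy-3,4-dimethylphenyl)ethan-1-one, via 2,3-dimethylphenyl acetate 2 (not isolated)
Conditions: AcCl, neat, 60 °C; then AlCl3, 140 °C; aq. HCl, steam distillation
Reagents that add atoms: acetyl chloride, CC(Cl)=O
Why: O-acetylation then AlCl3-mediated Fries rearrangement, which at high temperature without solvent favours the chelated ortho-hydroxy ketone at the only free ortho carbon, the steam-volatile ortho isomer being separable from any para ketone.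

Step 2
Reactants: 3 1-(2-hydroxy-3,4-dimethylphenyl)ethan-1-one
Product: 4 6-acetyl-2,3-dimethylphenyl trifluoromethanesulfonate
Conditions: Tf2O, pyridine, CH2Cl2, 0 °C
Reagents that add atoms: trifluoromethanesulfonic anhydride, FC(F)(F)S(=O)(=O)OS(=O)(=O)C(F)(F)F
Why: Standard aryl triflate formation from a phenol, with the ketone inert to the conditions.

Step 3
Reactants: 4 6-acetyl-2,3-dimethylphenyl trifluoromethanesulfonate; 5 (3,5-dimethoxyphenyl)boronic acid
Product: 6 1-[2-(3,5-dimethoxyphenyl)-3,4-dimethylphenyl]ethan-1-one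
Conditions: Pd(OAc)2 (3 mol %), SPhos (6 mol %), K3PO4, toluene/H2O, 90 °C
Reagents that add atoms: none
Why: Suzuki–Miyaura coupling, in which the ortho-acyl triflate adds readily to zerovalent palladium and the bulky biaryl phosphine allows coupling at a carbon flanked by acetyl and methyl with an unhindered boronic acid.

Step 4
Reactants: 6 1-[2-(3,5-dimethoxyphenyl)-3,4-dimethylphenyl]ethan-1-one
Product: 8 2-diazo-1-[2-(3,5-dimethoxyphenyl)-3,4-dimethylphenyl]ethan-1-one, via trifluoromethyl diketone 7 (not isolated)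
Conditions: LiN(SiMe3)2, THF, −78 °C; CF3CO2CH2CF3; then 4-AcNHC6H4SO2N3, Et3N, H2O, MeCN, 20 °C
Reagents that add atoms: 4-acetamidobenzenesulfonyl azide, CC(=O)Nc1ccc(cc1)S(=O)(=O)N=[N+]=[N-]
Why: Detrifluoroacetylative diazo transfer, in which Claisen trifluoroacetylation of the methyl ketone enolate activates the methyl carbon for Regitz diazo transfer and the trifluoroacetyl group leaves on the sulfonamide.

Step 5
Reactants: 9 3-phenylisoxazole; 10 triisopropylsilyl trifluoromethanesulfonate
Product: 13 (triisopropylsilyloxy)acetylene, via 5-lithio-3-phenylisoxazole 11 (not isolated), via lithium ethynolate 12 (not isolated)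
Conditions: n-BuLi, THF, −78 → −20 °C; then 10, −78 → 0 °C; distillation
Reagents that add atoms: none
Why: Deprotonation at C5 of the 3-arylisoxazole is followed by anionic cycloreversion to benzonitrile and the lithium ynolate, which the hard, bulky silyl triflate silylates on oxygen (silyl ynol ether formation from an ynolate).

Step 6
Reactants: 8 2-diazo-1-[2-(3,5-dimethoxyphenyl)-3,4-dimethylphenyl]ethan-1-one; 13 (triisopropylsilyloxy)acetylene
Product: 18 5-(3,5-dimethoxyphenyl)-6,7-dimethyl-3-[(triisopropylsilyl)oxy]naphthalen-1-ol, via arylketene 14 (not isolated), via 4-aryl-3-siloxycyclobutenone 15 (not isolated), via dienylketene 16 (not isolated), via 4aH-naphthalen-1-one 17 (not isolated)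
Conditions: hν (medium-pressure Hg lamp, Pyrex), 13 (3 equiv), ClCH2CH2Cl, 20 °C; then 80 °C
Reagents that add atoms: none
Why: Light expels N2 from 8 and ring B carbon C8a shifts to the carbene carbon (Wolff rearrangement) to give arylketene 14, whose carbonyl carbon is attacked by the electron-rich CH terminus of 13, so that a [2+2] cycloaddition forms C5–C6 and C7–C8 and gives cyclobutenone 15. At 80 °C 15 opens reversibly (4π electrocyclic) to dienylketene 16, and the isomer with the aryl group cis to the ketene arm closes ring A by a thermal 6π electrocyclisation onto the arene that forms C4a–C5, after which dienone 17 enolises to the naphthol. The closest known reaction is the second-generation Danheiser benzannulation of aryl diazo ketones with siloxyalkynes, which gives 3-siloxy-1-naphthols. No stereocentre is formed. Two selectivities are needed: the orientation of the alkyne, secured by the oxygen-induced polarisation of 13 (oxygen ends at C7, hydrogen at C6), and the site of closure, secured because C1 already bears ring C and C4a is the only free ortho carbon. Ring C stands nearly perpendicular to ring B between the C2 methyl and the ketene arm, and the excess of 13 should intercept 14 at 20 °C before the ketene can acylate the dimethoxyphenyl ring.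

Step 7
Reactants: 18 5-(3,5-dimethoxyphenyl)-6,7-dimethyl-3-[(triisopropylsilyl)oxy]naphthalen-1-ol
Product: 20 1-(3,5-dimethoxyphenyl)-5,7-dimethoxy-2,3-dimethylnaphthalene, via 5-methoxy silyl ether 19 (not isolated)
Conditions: MeI (excess), K2CO3, DMF, 20 °C; then Bu4NF, THF, 20 °C
Reagents that add atoms: iodomethane, CI
Why: Williamson O-methylation of the free naphthol, then fluoride cleavage of the aryl silyl ether with methylation of the liberated naphthoxide in the same flask, so the air-sensitive free 1,3-naphthalenediol never appears.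

Step 8
Reactants: 20 1-(3,5-dimethoxyphenyl)-5,7-dimethoxy-2,3-dimethylnaphthalene
Product: 23 sacidumlignan A [5-(4-hydroxy-3,5-dimethoxyphenyl)-1,3-dimethoxy-6,7-dimethylnaphthalen-2-ol], via 6,4'-dilithio derivative 21 (not isolated), via 6,4'-bis(dimethoxyboryl) derivative 22 (not isolated)
Conditions: n-BuLi (4 equiv), TMEDA, THF, 0 → 20 °C; B(OMe)3, −78 → 20 °C; then 30% H2O2, AcOH, 0 °C
Reagents that add atoms: hydrogen peroxide, OO
Why: Twofold directed ortho-lithiation removes in each ring the only hydrogen flanked by two methoxy groups (C6 and C4'), as in 1,3-dimethoxybenzene, and the aryllithiums are borylated and oxidised in the same flask (lithiation–borylation–oxidation) before the hindered boron groups can be lost by protonation.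

**Compound list**

1 | 2,3-dimethylphenol | Cc1cccc(O)c1C | starting material
2 | 2,3-dimethylphenyl acetate | CC(=O)Oc1cccc(C)c1C | intermediate
3 | 1-(2-hydroxy-3,4-dimethylphenyl)ethan-1-one | CC(=O)c1ccc(C)c(C)c1O | intermediate
4 | 6-acetyl-2,3-dimethylphenyl trifluoromethanesulfonate | CC(=O)c1ccc(C)c(C)c1OS(=O)(=O)C(F)(F)F | intermediate
5 | (3,5-dimethoxyphenyl)boronic acid | COc1cc(OC)cc(B(O)O)c1 | starting material
6 | 1-[2-(3,5-dimethoxyphenyl)-3,4-dimethylphenyl]ethan-1-one | CC(=O)c1ccc(C)c(C)c1-c1cc(OC)cc(OC)c1 | intermediate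
7 | 1-[2-(3,5-dimethoxyphenyl)-3,4-dimethylphenyl]-4,4,4-trifluorobutane-1,3-dione (trifluoromethyl diketone, formed as its lithium enolate) | O=C(CC(=O)C(F)(F)F)c1ccc(C)c(C)c1-c1cc(OC)cc(OC)c1 | intermediate
8 | 2-diazo-1-[2-(3,5-dimethoxyphenyl)-3,4-dimethylphenyl]ethan-1-one | [N-]=[N+]=CC(=O)c1ccc(C)c(C)c1-c1cc(OC)cc(OC)c1 | intermediate
9 | 3-phenylisoxazole (3-phenyl-1,2-oxazole) | c1ccc(cc1)-c1ccon1 | starting material
10 | triisopropylsilyl trifluoromethanesulfonate | CC(C)[Si](OS(=O)(=O)C(F)(F)F)(C(C)C)C(C)C | starting material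
11 | 5-lithio-3-phenylisoxazole | [Li]c1cc(-c2ccccc2)no1 | intermediate
12 | lithium ethynolate | [Li+].[O-]C#C | intermediate
13 | (triisopropylsilyloxy)acetylene | C#CO[Si](C(C)C)(C(C)C)C(C)C | intermediate
14 | 2-[2-(3,5-dimethoxyphenyl)-3,4-dimethylphenyl]ethen-1-one (arylketene) | O=C=Cc1ccc(C)c(C)c1-c1cc(OC)cc(OC)c1 | intermediate
15 | 4-[2-(3,5-dimethoxyphenyl)-3,4-dimethylphenyl]-3-[(triisopropylsilyl)oxy]cyclobut-2-en-1-one (racemic) | O=C1C=C(O[Si](C(C)C)(C(C)C)C(C)C)C1c1ccc(C)c(C)c1-c1cc(OC)cc(OC)c1 | intermediate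
16 | 4-[2-(3,5-dimethoxyphenyl)-3,4-dimethylphenyl]-3-[(triisopropylsilyl)oxy]buta-1,3-dien-1-one (dienylketene, aryl cis to the ketene arm) | O=C=C/C(O[Si](C(C)C)(C(C)C)C(C)C)=C\c1ccc(C)c(C)c1-c1cc(OC)cc(OC)c1 | intermediate
17 | 5-(3,5-dimethoxyphenyl)-6,7-dimethyl-3-[(triisopropylsilyl)oxy]naphthalen-1(8aH)-one (keto tautomer of 18, racemic) | O=C1C=C(O[Si](C(C)C)(C(C)C)C(C)C)C=C2C(-c3cc(OC)cc(OC)c3)=C(C)C(C)=CC12 | intermediate
18 | 5-(3,5-dimethoxyphenyl)-6,7-dimethyl-3-[(triisopropylsilyl)oxy]naphthalen-1-ol | COc1cc(OC)cc(-c2c(C)c(C)cc3c(O)cc(O[Si](C(C)C)(C(C)C)C(C)C)cc23)c1 | intermediate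
19 | {[8-(3,5-dimethoxyphenyl)-4-methoxy-6,7-dimethylnaphthalen-2-yl]oxy}triisopropylsilane (C5 OMe, C7 OSi) | COc1cc(OC)cc(-c2c(C)c(C)cc3c(OC)cc(O[Si](C(C)C)(C(C)C)C(C)C)cc23)c1 | intermediate
20 | 1-(3,5-dimethoxyphenyl)-5,7-dimethoxy-2,3-dimethylnaphthalene | COc1cc(OC)cc(-c2c(C)c(C)cc3c(OC)cc(OC)cc23)c1 | intermediate
21 | 6,4'-dilithio derivative of 20 | [Li]c1c(OC)cc(-c2c(C)c(C)cc3c(OC)c([Li])c(OC)cc23)cc1OC | intermediate
22 | 6,4'-bis(dimethoxyboryl) derivative of 20 | COB(OC)c1c(OC)cc(-c2c(C)c(C)cc3c(OC)c(B(OC)OC)c(OC)cc23)cc1OC | intermediate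
23 | sacidumlignan A, 5-(4-hydroxy-3,5-dimethoxyphenyl)-1,3-dimethoxy-6,7-dimethylnaphthalen-2-ol | COc1cc(-c2c(C)c(C)cc3c(OC)c(O)c(OC)cc23)cc(OC)c1O | target

**Count and risks**

Total steps: 8. Longest linear sequence: 7 (steps 1, 2, 3, 4, 6, 7, 8 from 2,3-dimethylphenol); step 5 is a one-step branch.

Step 8, twofold lithiation and hydroxylation. The second metalation may stall once the first aryllithium has formed and aggregated, leaving singly hydroxylated material, or the 2,6-dimethoxyaryl boron groups may be protonated off before oxidation. The fallback brings the ring C oxygen in with ring C, so that only one lithiation is needed; it sets out from 4 and returns at 23.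
- Suzuki coupling of 4 with purchased 2,6-dimethoxy-4-(4,4,5,5-tetramethyl-1,3,2-dioxaborolan-2-yl)phenol under the step 3 conditions should give 1-[2-(4-hydroxy-3,5-dimethoxyphenyl)-3,4-dimethylphenyl]ethan-1-one F1.
- MOMCl and i-Pr2NEt in CH2Cl2 should give the methoxymethyl ether 1-{2-[3,5-dimethoxy-4-(methoxymethoxy)phenyl]-3,4-dimethylphenyl}ethan-1-one F2.
- Diazo transfer as in step 4 should give 2-diazo-1-{2-[3,5-dimethoxy-4-(methoxymethoxy)phenyl]-3,4-dimethylphenyl}ethan-1-one F3.
- Benzannulation with 13 as in step 6 should give 5-[3,5-dimethoxy-4-(methoxymethoxy)phenyl]-6,7-dimethyl-3-[(triisopropylsilyl)oxy]naphthalen-1-ol F4.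
- The step 7 conditions should give 1-[3,5-dimethoxy-4-(methoxymethoxy)phenyl]-5,7-dimethoxy-2,3-dimethylnaphthalene F5.
- A single lithiation at C6 (n-BuLi, TMEDA), B(OMe)3 and H2O2/AcOH should give 5-[3,5-dimethoxy-4-(methoxymethoxy)phenyl]-1,3-dimethoxy-6,7-dimethylnaphthalen-2-ol F6; ring C then has no hydrogen between two oxygens.
- HCl in MeOH removes the acetal and gives 23.

Step 5, siloxyalkyne from the isoxazole. n-BuLi may add to the ring C=N or to the liberated benzonitrile instead of deprotonating C5, the ynolate may be silylated on carbon to a silylketene, or the volatile ynol ether may be lost on separation from benzonitrile. The fallback replaces the silyl ynol ether by an alkyl ynol ether that already carries the C7 methyl; it sets out from 8 and returns at 20.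
- Methoxyacetylene F7 is made from chloroacetaldehyde dimethyl acetal with NaNH2 in liquid NH3.
- It is used in excess in the irradiation of 8 in a sealed Pyrex tube, followed by heating. The same cascade should give 5-(3,5-dimethoxyphenyl)-3-methoxy-6,7-dimethylnaphthalen-1-ol F8.
- MeI and K2CO3 in DMF convert F8 into 20.

Step 6, benzannulation. The photogenerated arylketene may dimerise or acylate ring C before it meets the alkyne, or continued irradiation may degrade the cyclobutenone and the electron-rich biaryl. The fallback generates the same ketene without light; it sets out from 8 and returns at 18.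
- Wolff rearrangement of 8 in aqueous THF with PhCO2Ag and Et3N (Arndt–Eistert conditions) should give [2-(3,5-dimethoxyphenyl)-3,4-dimethylphenyl]acetic acid F9.
- (COCl)2 with catalytic DMF gives [2-(3,5-dimethoxyphenyl)-3,4-dimethylphenyl]acetyl chloride F10.
- Slow addition of Et3N to F10 and 13 in CH2Cl2 at 20 °C forms the ketene by dehydrochlorination and the cyclobutenone by [2+2] addition; heating in toluene at 80–110 °C then gives 18.

Further compounds
F1 | step 8 | 1-[2-(4-hydroxy-3,5-dimethoxyphenyl)-3,4-dimethylphenyl]ethan-1-one | CC(=O)c1ccc(C)c(C)c1-c1cc(OC)c(O)c(OC)c1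
F2 | step 8 | 1-{2-[3,5-dimethoxy-4-(methoxymethoxy)phenyl]-3,4-dimethylphenyl}ethan-1-one | CC(=O)c1ccc(C)c(C)c1-c1cc(OC)c(OCOC)c(OC)c1
F3 | step 8 | 2-diazo-1-{2-[3,5-dimethoxy-4-(methoxymethoxy)phenyl]-3,4-dimethylphenyl}ethan-1-one | [N-]=[N+]=CC(=O)c1ccc(C)c(C)c1-c1cc(OC)c(OCOC)c(OC)c1
F4 | step 8 | 5-[3,5-dimethoxy-4-(methoxymethoxy)phenyl]-6,7-dimethyl-3-[(triisopropylsilyl)oxy]naphthalen-1-ol | COCOc1c(OC)cc(-c2c(C)c(C)cc3c(O)cc(O[Si](C(C)C)(C(C)C)C(C)C)cc23)cc1OC
F5 | step 8 | 1-[3,5-dimethoxy-4-(methoxymethoxy)phenyl]-5,7-dimethoxy-2,3-dimethylnaphthalene | COCOc1c(OC)cc(-c2c(C)c(C)cc3c(OC)cc(OC)cc23)cc1OC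
F6 | step 8 | 5-[3,5-dimethoxy-4-(methoxymethoxy)phenyl]-1,3-dimethoxy-6,7-dimethylnaphthalen-2-ol | COCOc1c(OC)cc(-c2c(C)c(C)cc3c(OC)c(O)c(OC)cc23)cc1OC
F7 | step 5 | methoxyacetylene (methoxyethyne) | COC#C
F8 | step 5 | 5-(3,5-dimethoxyphenyl)-3-methoxy-6,7-dimethylnaphthalen-1-ol | COc1cc(OC)cc(-c2c(C)c(C)cc3c(O)cc(OC)cc23)c1
F9 | step 6 | [2-(3,5-dimethoxyphenyl)-3,4-dimethylphenyl]acetic acid | OC(=O)Cc1ccc(C)c(C)c1-c1cc(OC)cc(OC)c1
F10 | step 6 | [2-(3,5-dimethoxyphenyl)-3,4-dimethylphenyl]acetyl chloride | ClC(=O)Cc1ccc(C)c(C)c1-c1cc(OC)cc(OC)c1
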